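**Plan**
- Retrosynthesis: the phenol O–benzyl bond is cut last. The C3–H and C4–H bonds are then removed to give a planar butenolide. C2–C3 and C2–O1 are cut together (loss of CO) to a (Z)-3-iodoallylic alcohol. Its C–I bond and its bond from the alkene to the vanillyl-type benzyl carbon lead back to an alkynol, and the alkyne–benzyl C–C bond leads back to propargyl alcohol and 3,4,5-trimethoxybenzyl chloride.
- Feature used: in the lactone ring O1–C2–C3–C4–C5 the carbonyl carbon C2 lies between O1 and C3, and C3 and C4 carry benzyl groups that differ only in remote aryl substituents. A C3–I bond held cis to the C5 hydroxyl lets CO enter last and fixes which benzyl group sits next to the carbonyl.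
- Forward: the chain is joined first (alkynylation, then hydroxyl-directed benzylmagnesiation and iodination). The only ring, the lactone, is closed by carbonylation. Reduction, epimerisation and debenzylation follow.
- Stereochemistry: C4 (R) comes from ligand-controlled hydride delivery to the Si face of C4 of the butenolide. C3 (R) comes from base equilibration to the trans lactone.

Key step: step 4

Assumption: (S)-DTBM-SEGPHOS is written in step 5 as the ligand antipode expected to give the 4R series; if the first run gave 4S, the (R)-ligand would be used and nothing else would change.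
Assumption: 4-benzyloxy-3-methoxybenzyl alcohol (O-benzylvanillyl alcohol) is taken as a purchased material.

**Step 1**
Reactants: 1 propargyl alcohol; 2 3,4,5-trimethoxybenzyl chloride
Product: 4 4-(3,4,5-trimethoxyphenyl)but-2-yn-1-ol, via bis(bromomagnesium) derivative of propargyl alcohol 3 (not isolated)
Conditions: EtMgBr (2.1 equiv), THF, 0 °C to rt; CuCl (10 mol%), then 2, 60 °C; aq. NH4Cl
Reagents that add atoms: none
Why: Copper-catalysed alkylation of an alkynyl Grignard reagent, in which the C-magnesiated carbon of 3 is transferred through a copper acetylide onto the activated benzylic chloride while the magnesium alkoxide is too poor a nucleophile to be O-benzylated.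

**Step 2**
Reactants: 5 4-benzyloxy-3-methoxybenzyl alcohol
Product: 6 4-benzyloxy-3-methoxybenzyl chloride
Conditions: SOCl2 (1.2 equiv), CH2Cl2, 0 °C to rt; used crude
Reagents that add atoms: thionyl chloride, O=S(Cl)Cl
Why: Deoxychlorination through the alkyl chlorosulfite is fast for an electron-rich benzylic alcohol, and the aryl benzyl and aryl methyl ethers are inert to SOCl2 and HCl at this temperature.

**Step 3**
Reactants: 4 4-(3,4,5-trimethoxyphenyl)but-2-yn-1-ol; 6 4-benzyloxy-3-methoxybenzyl chloride
Product: 10 (Z)-2-(4-benzyloxy-3-methoxybenzyl)-3-iodo-4-(3,4,5-trimethoxyphenyl)but-2-en-1-ol, via 4-benzyloxy-3-methoxybenzylmagnesium chloride 7 (not isolated), via chloromagnesium 4-(3,4,5-trimethoxyphenyl)but-2-yn-1-olate 8 (not isolated), via cyclic alkenylmagnesium alkoxide 9 (not isolated)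
Conditions: (a) 6, Mg turnings, 2-MeTHF, 0 °C, slow addition (gives 7); (b) 4, MeMgCl (1.0 equiv), THF, −20 °C (gives 8); then 7 (2 equiv), CuI (10 mol%), THF–toluene, −20 °C to rt (gives 9); (c) I2, THF, −40 to 0 °C; aq. Na2S2O3
Reagents that add atoms: iodine, II
Why: Hydroxyl-directed, copper-catalysed anti-carbomagnesiation of a 2-alkyn-1-ol, in which the alkoxide magnesium delivers the benzyl carbon of 7 to the proximal alkyne carbon (future lactone C4) and leaves magnesium on the distal carbon (future lactone C3) within the five-membered chelate 9, whose C–Mg bond is iodinated with retention so that iodine ends up cis to CH2OH (Z).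

**Step 4**
Reactants: 10 (Z)-2-(4-benzyloxy-3-methoxybenzyl)-3-iodo-4-(3,4,5-trimethoxyphenyl)but-2-en-1-ol
Product: 11 4-(4-benzyloxy-3-methoxybenzyl)-3-(3,4,5-trimethoxybenzyl)furan-2(5H)-one
Conditions: Pd(PPh3)4 (5 mol%), CO (1 atm), K2CO3 (2 equiv), THF, 50 °C
Reagents that add atoms: carbon monoxide, [C-]#[O+]
Why: Zerovalent palladium inserts into the alkenyl C–I bond of 10 with retention of the Z geometry, CO inserts into the alkenyl–palladium bond (forming C2–C3), and the cis hydroxymethyl oxygen, deprotonated by K2CO3, attacks the acylpalladium carbon (forming C2–O1) and releases the catalyst. The closest known reaction type is the palladium-catalysed carbonylative lactonisation of (Z)-3-iodoallylic alcohols to butenolides. The lactone ring closes as a 5-exo-trig acyl substitution, the attacked C=O lying outside the forming five-membered ring. No stereocentre is created, since the product is planar and achiral. The selectivity needed is regiochemical: C2 must bond to the carbon that carries the 3,4,5-trimethoxybenzyl group; this is secured because CO can enter only at the iodinated carbon and only the hydroxymethyl group cis to it can reach the acyl group, both fixed by the chelate-controlled addition of step 3.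

**Step 5**
Reactants: 11 4-(4-benzyloxy-3-methoxybenzyl)-3-(3,4,5-trimethoxybenzyl)furan-2(5H)-one
Product: 12 (4R)-4-(4-benzyloxy-3-methoxybenzyl)-3-(3,4,5-trimethoxybenzyl)dihydrofuran-2(3H)-one as its C3 epimer mixture
Conditions: Cu(OAc)2·H2O (5 mol%), (S)-DTBM-SEGPHOS (5.5 mol%), (EtO)2MeSiH (2 equiv), t-BuOH (2 equiv), toluene, 0 °C to rt; aq. NH4F
Reagents that add atoms: none
Why: Proposed new method: the bisphosphine-ligated CuH formed from Cu(OAc)2 and the silane should add hydride to C4 (the beta carbon) and copper to the C3 enolate position; t-BuOH protonates the copper enolate and the silane turns CuOt-Bu back into CuH. The chiral ligand pocket distinguishes the in-ring C5H2–O edge from the exocyclic benzyl group, so hydride delivery to the Si face of C4 sets 4R, while C3 is protonated without control and is corrected in step 6. The closest known reactions are the bisphosphine–CuH asymmetric conjugate reduction of beta-monosubstituted butenolides and the carbene-ligated CuH conjugate reduction of tetrasubstituted enoates; the new element is enantiocontrol on a fully substituted butenolide alkene.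

**Step 6**
Reactants: 12 (4R)-4-(4-benzyloxy-3-methoxybenzyl)-3-(3,4,5-trimethoxybenzyl)dihydrofuran-2(3H)-one as its C3 epimer mixture
Product: 13 (3R,4R)-4-(4-benzyloxy-3-methoxybenzyl)-3-(3,4,5-trimethoxybenzyl)dihydrofuran-2(3H)-one
Conditions: DBU (0.5 equiv), toluene, 80 °C
Reagents that add atoms: none
Why: Base-mediated epimerisation, in which reversible enolisation at C3 funnels the cis epimer into the more stable trans-3,4-disubstituted lactone while C4, which has no acidic hydrogen, keeps its R configuration, so C3 becomes R.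

**Step 7**
Reactants: 13 (3R,4R)-4-(4-benzyloxy-3-methoxybenzyl)-3-(3,4,5-trimethoxybenzyl)dihydrofuran-2(3H)-one
Product: 14 hernanol
Conditions: H2 (1 atm), Pd/C (10 wt% Pd), EtOAc–EtOH, rt
Reagents that add atoms: none
Why: Hydrogenolysis of the aryl benzyl ether over palladium on carbon frees the phenol under neutral conditions that leave the lactone, the methyl ethers and both stereocentres untouched.

**Compound list**
1 | propargyl alcohol | C#CCO | starting material
2 | 3,4,5-trimethoxybenzyl chloride | COc1cc(CCl)cc(OC)c1OC | starting material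
3 | bis(bromomagnesium) derivative of propargyl alcohol | Br[Mg]C#CCO[Mg]Br | intermediate (not isolated)
4 | 4-(3,4,5-trimethoxyphenyl)but-2-yn-1-ol | OCC#CCc1cc(OC)c(OC)c(OC)c1 | intermediate
5 | 4-benzyloxy-3-methoxybenzyl alcohol | COc1cc(CO)ccc1OCc1ccccc1 | starting material
6 | 4-benzyloxy-3-methoxybenzyl chloride | COc1cc(CCl)ccc1OCc1ccccc1 | intermediate
7 | 4-benzyloxy-3-methoxybenzylmagnesium chloride | COc1cc(C[Mg]Cl)ccc1OCc1ccccc1 | intermediate (not isolated)
8 | chloromagnesium 4-(3,4,5-trimethoxyphenyl)but-2-yn-1-olate | Cl[Mg]OCC#CCc1cc(OC)c(OC)c(OC)c1 | intermediate (not isolated)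
9 | 4-(4-benzyloxy-3-methoxybenzyl)-3-(3,4,5-trimethoxybenzyl)-2,5-dihydro-1,2-oxamagnesole (cyclic alkenylmagnesium alkoxide) | COc1cc(CC2=C(Cc3cc(OC)c(OC)c(OC)c3)[Mg]OC2)ccc1OCc1ccccc1 | intermediate (not isolated)
10 | (Z)-2-(4-benzyloxy-3-methoxybenzyl)-3-iodo-4-(3,4,5-trimethoxyphenyl)but-2-en-1-ol | OC/C(Cc1ccc(OCc2ccccc2)c(OC)c1)=C(\I)Cc1cc(OC)c(OC)c(OC)c1 | intermediate
11 | 4-(4-benzyloxy-3-methoxybenzyl)-3-(3,4,5-trimethoxybenzyl)furan-2(5H)-one | O=C1OCC(Cc2ccc(OCc3ccccc3)c(OC)c2)=C1Cc1cc(OC)c(OC)c(OC)c1 | intermediate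
12 | (4R)-4-(4-benzyloxy-3-methoxybenzyl)-3-(3,4,5-trimethoxybenzyl)dihydrofuran-2(3H)-one, C3 epimer mixture | COc1cc(C[C@H]2COC(=O)C2Cc2cc(OC)c(OC)c(OC)c2)ccc1OCc1ccccc1 | intermediate
13 | (3R,4R)-4-(4-benzyloxy-3-methoxybenzyl)-3-(3,4,5-trimethoxybenzyl)dihydrofuran-2(3H)-one | COc1cc(C[C@H]2COC(=O)[C@@H]2Cc2cc(OC)c(OC)c(OC)c2)ccc1OCc1ccccc1 | intermediate
14 | hernanol, (3R,4R)-4-(4-hydroxy-3-methoxybenzyl)-3-(3,4,5-trimethoxybenzyl)dihydrofuran-2(3H)-one | COc1cc(C[C@H]2COC(=O)[C@@H]2Cc2cc(OC)c(OC)c(OC)c2)ccc1O | target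

**Step count**
Total: 7 steps. Longest linear sequence: 6 steps (1 or 2, then 3, 4, 5, 6, 7).

**Steps most likely to fail**

Step 5 (Proposed new method). Hydrocupration of the tetrasubstituted C3=C4 bond may be too slow, or the two faces of C4 may be poorly discriminated because C4 carries two methylene groups of similar size. The fallback uses known chemistry and sets out from butenolide 11. Conjugate reduction with NaBH4 and NiCl2·6H2O in MeOH–THF at 0 °C should give racemic cis/trans 4-(4-benzyloxy-3-methoxybenzyl)-3-(3,4,5-trimethoxybenzyl)dihydrofuran-2(3H)-one F1. DBU in toluene at 80 °C should converge this on the racemic trans-lactone F2. Preparative chromatography on a chiral stationary phase (amylose tris(3,5-dimethylphenylcarbamate)) would then supply the (3R,4R) enantiomer, which is compound 13, where the route is rejoined.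

Step 3. The benzylic Grignard reagent may deprotonate the methylene of 4 that is flanked by aryl and alkyne, leading to propargyl-to-allenyl isomerisation instead of addition, and Wurtz homocoupling may erode the formation of 7. The fallback sets out from chloride 6 and fixes the alkene geometry through a keto ester instead of an alkyne.
- 3,4,5-Trimethoxyphenylacetic acid is condensed with Meldrum's acid (DCC, DMAP, CH2Cl2) to 5-[(3,4,5-trimethoxyphenyl)acetyl]-2,2-dimethyl-1,3-dioxane-4,6-dione F3.
- Methanolysis at reflux gives methyl 3-oxo-4-(3,4,5-trimethoxyphenyl)butanoate F4.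
- C-Alkylation with 6 (K2CO3, acetone, 50 °C) gives methyl 2-(4-benzyloxy-3-methoxybenzyl)-3-oxo-4-(3,4,5-trimethoxyphenyl)butanoate F5.
- The chelated sodium enolate (NaH, then Tf2O, CH2Cl2, −78 to 0 °C) should give methyl (Z)-2-(4-benzyloxy-3-methoxybenzyl)-3-(trifluoromethylsulfonyloxy)-4-(3,4,5-trimethoxyphenyl)but-2-enoate F6.
- i-Bu2AlH (CH2Cl2, −78 °C) reduces the ester to (Z)-3-(4-benzyloxy-3-methoxybenzyl)-4-hydroxy-1-(3,4,5-trimethoxyphenyl)but-2-en-2-yl trifluoromethanesulfonate F7.
- The same carbonylative closure (Pd(PPh3)4, CO 1 atm, K2CO3, LiCl, MeCN, 60 °C), now on the alkenyl triflate, forms C2–C3 and C2–O1 and rejoins the route at butenolide 11.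

Step 4. Oxidative addition and CO insertion at the hindered, fully substituted alkenyl iodide may be slow, so that reductive loss of iodine or decomposition of the light-sensitive iodide competes. The fallback sets out from the cyclic alkenylmagnesium alkoxide 9, generated as in step 3. Carbon dioxide is passed in at −20 °C to rt in place of iodine, and acidification with 2 M HCl liberates (Z)-3-(4-benzyloxy-3-methoxybenzyl)-4-hydroxy-2-(3,4,5-trimethoxybenzyl)but-2-enoic acid F8. This acid should lactonise spontaneously to butenolide 11, where the route is rejoined. The same two bonds to C2 are made, by polar carboxylation of the C–Mg bond instead of palladium-catalysed CO insertion.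

**Further compounds**
F1 | step 5 | racemic cis/trans 4-(4-benzyloxy-3-methoxybenzyl)-3-(3,4,5-trimethoxybenzyl)dihydrofuran-2(3H)-one | COc1cc(CC2COC(=O)C2Cc2cc(OC)c(OC)c(OC)c2)ccc1OCc1ccccc1
F2 | step 5 | racemic trans-4-(4-benzyloxy-3-methoxybenzyl)-3-(3,4,5-trimethoxybenzyl)dihydrofuran-2(3H)-one (3R,4R plus 3S,4S) | COc1cc(C[C@H]2COC(=O)[C@@H]2Cc2cc(OC)c(OC)c(OC)c2)ccc1OCc1ccccc1.COc1cc(C[C@@H]2COC(=O)[C@H]2Cc2cc(OC)c(OC)c(OC)c2)ccc1OCc1ccccc1
F3 | step 3 | 5-[(3,4,5-trimethoxyphenyl)acetyl]-2,2-dimethyl-1,3-dioxane-4,6-dione | COc1cc(CC(=O)C2C(=O)OC(C)(C)OC2=O)cc(OC)c1OC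
F4 | step 3 | methyl 3-oxo-4-(3,4,5-trimethoxyphenyl)butanoate | COC(=O)CC(=O)Cc1cc(OC)c(OC)c(OC)c1
F5 | step 3 | methyl 2-(4-benzyloxy-3-methoxybenzyl)-3-oxo-4-(3,4,5-trimethoxyphenyl)butanoate | COC(=O)C(Cc1ccc(OCc2ccccc2)c(OC)c1)C(=O)Cc1cc(OC)c(OC)c(OC)c1
F6 | step 3 | methyl (Z)-2-(4-benzyloxy-3-methoxybenzyl)-3-(trifluoromethylsulfonyloxy)-4-(3,4,5-trimethoxyphenyl)but-2-enoate | COC(=O)/C(Cc1ccc(OCc2ccccc2)c(OC)c1)=C(\OS(=O)(=O)C(F)(F)F)Cc1cc(OC)c(OC)c(OC)c1
F7 | step 3 | (Z)-3-(4-benzyloxy-3-methoxybenzyl)-4-hydroxy-1-(3,4,5-trimethoxyphenyl)but-2-en-2-yl trifluoromethanesulfonate | OC/C(Cc1ccc(OCc2ccccc2)c(OC)c1)=C(\OS(=O)(=O)C(F)(F)F)Cc1cc(OC)c(OC)c(OC)c1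
F8 | step 4 | (Z)-3-(4-benzyloxy-3-methoxybenzyl)-4-hydroxy-2-(3,4,5-trimethoxybenzyl)but-2-enoic acid | OC/C(Cc1ccc(OCc2ccccc2)c(OC)c1)=C(\C(O)=O)Cc1cc(OC)c(OC)c(OC)c1
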